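The route builds the coumarin benzo ring (C4a, C5, C6, C7, C8, C8a) instead of desymmetrizing a phloroglucinol. That ring carries three oxygens in a 1,3,5 relationship that all differ (lactone O1 on C8a, OMe on C5, OH on C7), next to C4a, which bears C4. A Danheiser benzannulation of 3-(benzyloxy)cyclobutenone with a 1-methoxyalkyne forms C8a–C4a, C5–C6 and C8a–C8 in one operation and delivers the oxygens as free OH, OMe and OBn. The alkyne is a silyl-protected 5-methoxypent-4-yn-1-ol carrying the 5-methoxy-2,2-dimethylchroman-6-yl group at C2, made from a 3-aryloxetane and lithium methoxyacetylide. Lactonization, dehydrogenation and debenzylation finish the synthesis.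

Key step: step 11

Remark: the target is achiral, so the single stereocentre that appears in 9 and is carried from 13 to 27 is used as the racemate; it is destroyed when C3=C4 is introduced in step 14. 3-Ethoxycyclobut-2-en-1-one and 3-methylbut-2-enal are taken as purchasable.

Step 1
Reactants: 1 2,4-dihydroxyacetophenone; 2 3-methylbut-2-enal
Product: 3 1-(5-hydroxy-2,2-dimethyl-2H-chromen-6-yl)ethan-1-one
Conditions: pyridine, 140 °C (sealed vessel)
Reagents that add atoms: none
Why: Pyridine-mediated chromenylation, in which aldol-type condensation of the enal at the ring carbon between the two oxygens, loss of water and oxa-6π electrocyclization close the 2H-pyran on the 4-OH, because the 2-OH stays locked in a hydrogen bond to the acetyl group.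

Step 2
Reactants: 3 1-(5-hydroxy-2,2-dimethyl-2H-chromen-6-yl)ethan-1-one
Product: 4 1-(5-hydroxy-2,2-dimethylchroman-6-yl)ethan-1-one
Conditions: H2 (1 atm), 10% Pd/C, EtOAc, rt
Reagents that add atoms: none
Why: Heterogeneous catalytic hydrogenation saturates the styrene-type chromene alkene quickly, while the hydrogen-bonded aryl ketone is left alone at 1 atm and room temperature.

Step 3
Reactants: 4 1-(5-hydroxy-2,2-dimethylchroman-6-yl)ethan-1-one
Product: 5 1-(5-methoxy-2,2-dimethylchroman-6-yl)ethan-1-one
Conditions: MeI, K2CO3, DMF, 50 °C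
Reagents that add atoms: iodomethane, CI
Why: Williamson O-methylation, for which the chelated phenol needs carbonate in warm DMF but which has no competing nucleophilic site.

Step 4
Reactants: 5 1-(5-methoxy-2,2-dimethylchroman-6-yl)ethan-1-one
Product: 6 methyl 2-(5-methoxy-2,2-dimethylchroman-6-yl)acetate
Conditions: PhI(OAc)2 (1.1 equiv), conc. H2SO4, HC(OMe)3, 60 °C
Reagents that add atoms: trimethyl orthoformate, COC(OC)OC
Why: Oxidative 1,2-aryl shift of an aryl methyl ketone with a trivalent iodine reagent, in which the ketone is ketalized, its enol ether is attacked at CH2 by the iodine electrophile and the electron-rich aryl group migrates as iodobenzene leaves, giving the methyl arylacetate.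

Step 5
Reactants: 6 methyl 2-(5-methoxy-2,2-dimethylchroman-6-yl)acetate
Product: 7 dimethyl 2-(5-methoxy-2,2-dimethylchroman-6-yl)malonate
Conditions: NaH, (MeO)2CO, THF, reflux; then aq. HCl
Reagents that add atoms: dimethyl carbonate, COC(=O)OC
Why: Crossed Claisen C-acylation of the ester enolate, driven to completion by deprotonation of the product malonate.

Step 6
Reactants: 7 dimethyl 2-(5-methoxy-2,2-dimethylchroman-6-yl)malonate
Product: 8 2-(5-methoxy-2,2-dimethylchroman-6-yl)propane-1,3-diol
Conditions: LiAlH4 (excess), THF, 0 °C → rt (malonate added to the hydride)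
Reagents that add atoms: none
Why: Hydride reduction of both ester groups, with the malonate added to cold excess LiAlH4 so that enolization and the elimination that follows it stay minor.

Step 7
Reactants: 8 2-(5-methoxy-2,2-dimethylchroman-6-yl)propane-1,3-diol
Product: 10 5-methoxy-2,2-dimethyl-6-(oxetan-3-yl)chroman, via monotosylate 9 (not isolated)
Conditions: n-BuLi (1.0 equiv), THF, 0 °C; TsCl (1.0 equiv); n-BuLi (1.0 equiv), 0 → 60 °C
Reagents that add atoms: none
Why: One-flask intramolecular Williamson etherification, in which the monolithium alkoxide is tosylated once and the second alkoxide displaces the tosylate in a 4-exo-tet closure, a standard way from 2-arylpropane-1,3-diols to 3-aryloxetanes.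

Step 8
Reactants: 10 5-methoxy-2,2-dimethyl-6-(oxetan-3-yl)chroman; 11 2-chloro-1,1-dimethoxyethane (chloroacetaldehyde dimethyl acetal)
Product: 13 racemic 5-methoxy-2-(5-methoxy-2,2-dimethylchroman-6-yl)pent-4-yn-1-ol, via lithium methoxyacetylide 12 (not isolated)
Conditions: 11, LiNEt2 (3 equiv per 11), THF, 0 °C; cannulated into BF3·OEt2 (in excess over acetylide, Et2NH and LiOMe), THF, −78 °C; then 10, −78 °C; sat. NaHCO3
Reagents that add atoms: none
Why: Yamaguchi–Hirao alkynylation, in which the acetylide made by double elimination and deprotonation of the chloroacetal is turned into its fluoroborate and opens the BF3-activated symmetrical oxetane at either CH2 without any basic elimination, so the new stereocentre forms as the racemate, and the work-up stays basic because the hydroxy ynol ether is acid-labile.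

Step 9
Reactants: 13 racemic 5-methoxy-2-(5-methoxy-2,2-dimethylchroman-6-yl)pent-4-yn-1-ol
Product: 14 racemic tert-butyl{[5-methoxy-2-(5-methoxy-2,2-dimethylchroman-6-yl)pent-4-yn-1-yl]oxy}dimethylsilane
Conditions: TBSCl, imidazole, DMF, 0 °C → rt
Reagents that add atoms: tert-butyldimethylsilyl chloride, CC(C)(C)[Si](C)(C)Cl
Why: Imidazole-mediated silylation of the primary alcohol under non-acidic conditions that the ynol ether tolerates, needed because a free alcohol would trap the ketene intermediates of step 11.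

Step 10
Reactants: 15 3-ethoxycyclobut-2-en-1-one
Product: 16 3-(benzyloxy)cyclobut-2-en-1-one
Conditions: BnOH (1.5 equiv), camphorsulfonic acid (cat.), toluene, 35 °C, reduced pressure (EtOH removed); chromatography to remove BnOH
Reagents that add atoms: benzyl alcohol, OCc1ccccc1
Why: Acid-catalysed alkoxy exchange of a vinylogous ester (conjugate addition of benzyl alcohol, loss of ethanol), pulled to the benzyl enol ether by removing ethanol below the temperature at which the cyclobutenone ring opens.

Step 11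
Reactants: 14 racemic tert-butyl{[5-methoxy-2-(5-methoxy-2,2-dimethylchroman-6-yl)pent-4-yn-1-yl]oxy}dimethylsilane; 16 3-(benzyloxy)cyclobut-2-en-1-one
Product: 21 racemic 5-(benzyloxy)-2-[3-(tert-butyldimethylsilyloxy)-2-(5-methoxy-2,2-dimethylchroman-6-yl)propyl]-3-methoxyphenol, via vinylketene 17 (not isolated), via vinylcyclobutenone 18 (not isolated), via dienylketene 19 (not isolated), via cyclohexadienone 20 (not isolated)
Conditions: 16 (1.5 equiv, in portions), degassed toluene, 80 °C → 110 °C; then K2CO3, MeOH, rt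
Reagents that add atoms: none
Why: Danheiser benzannulation (cyclobutenone plus alkoxyalkyne), here with a 3-alkoxycyclobutenone as the less usual four-carbon partner: thermal 4π electrocyclic opening of 16 gives vinylketene 17, which adds across the ynol ether in a regioselective [2+2] cycloaddition (bonds C8a–C4a and C5–C6) to give vinylcyclobutenone 18. A second 4π opening gives dienylketene 19, and the benzo ring (C4a, C5, C6, C7, C8, C8a) is closed by a 6π electrocyclization that forms C8a–C8, after which cyclohexadienone 20 tautomerizes to phenol 21. The selectivity that matters is the orientation of the [2+2] step, and the polarity of the partners fixes it: the alkyne carbon β to the methoxy oxygen is nucleophilic and bonds to the electrophilic ketene carbonyl carbon, so the side chain ends up ortho and OMe meta to the new hydroxyl, and the benzyloxy group of 16 becomes the C7 substituent. No stereocentre is formed in 21, since the transient one in 18 disappears on ring opening and the side-chain centre is a spectator. The silyl ether keeps the alcohol from trapping the ketenes, the methyl ynol ether cannot lose an alkene by retro-ene reaction, and the short K2CO3/MeOH treatment returns any phenol that was O-acylated by 17.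

Step 12
Reactants: 21 racemic 5-(benzyloxy)-2-[3-(tert-butyldimethylsilyloxy)-2-(5-methoxy-2,2-dimethylchroman-6-yl)propyl]-3-methoxyphenol
Product: 22 racemic 5-(benzyloxy)-2-[3-hydroxy-2-(5-methoxy-2,2-dimethylchroman-6-yl)propyl]-3-methoxyphenol
Conditions: Bu4NF, THF, 0 °C → rt
Reagents that add atoms: none
Why: Fluoride cleavage of the primary silyl ether, to which the phenol, the benzyl ether and the methyl ethers are inert.

Step 13
Reactants: 22 racemic 5-(benzyloxy)-2-[3-hydroxy-2-(5-methoxy-2,2-dimethylchroman-6-yl)propyl]-3-methoxyphenol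
Product: 25 racemic 7-(benzyloxy)-5-methoxy-3-(5-methoxy-2,2-dimethylchroman-6-yl)chroman-2-one, via hydroxy aldehyde 23 (not isolated), via lactol 24 (not isolated)
Conditions: pyridinium chlorochromate (C5H5NH)[CrO3Cl] (3 equiv), NaOAc, 4 Å MS, CH2Cl2, rt
Reagents that add atoms: none
Why: Oxidative lactonization with buffered chlorochromate, in which the primary alcohol gives the aldehyde, the neighbouring phenol captures it at once as the six-membered lactol, and the lactol is oxidized to the lactone, the last stage being the usual way from 5,7-dialkoxychroman-2-ols to dihydrocoumarins.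

Step 14
Reactants: 25 racemic 7-(benzyloxy)-5-methoxy-3-(5-methoxy-2,2-dimethylchroman-6-yl)chroman-2-one
Product: 28 7-(benzyloxy)-5-methoxy-3-(5-methoxy-2,2-dimethylchroman-6-yl)-2H-chromen-2-one, via selenide 26 (not isolated), via selenoxide 27 (not isolated)
Conditions: LiN(SiMe3)2, THF, −78 °C; PhSeBr, −78 °C; then AcOH, 30% H2O2, 0 °C → rt
Reagents that add atoms: none
Why: Reich selenoxide dehydrogenation, in which the lactone enolate (C3–H is benzylic and alpha to the carbonyl) is selenenylated and the selenoxide undergoes syn elimination with a C4 hydrogen, the only β-hydrogens present, so the coumarin forms without exposing the chroman benzylic CH2 to a hydride-abstracting oxidant such as DDQ.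

Step 15
Reactants: 28 7-(benzyloxy)-5-methoxy-3-(5-methoxy-2,2-dimethylchroman-6-yl)-2H-chromen-2-one
Product: 29 7-hydroxy-5-methoxy-3-(5-methoxy-2,2-dimethylchroman-6-yl)-2H-chromen-2-one
Conditions: H2 (1 atm), 10% Pd/C, EtOAc–MeOH, rt
Reagents that add atoms: none
Why: Hydrogenolysis of the benzyl aryl ether at 1 atm, conditions under which the trisubstituted, aryl-conjugated C3=C4 bond of the coumarin is not reduced.

Compound list
1 | 2,4-dihydroxyacetophenone | CC(=O)c1ccc(O)cc1O | starting material
2 | 3-methylbut-2-enal | CC(C)=CC=O | starting material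
3 | 1-(5-hydroxy-2,2-dimethyl-2H-chromen-6-yl)ethan-1-one | CC(=O)c1ccc2OC(C)(C)C=Cc2c1O | intermediate
4 | 1-(5-hydroxy-2,2-dimethylchroman-6-yl)ethan-1-one | CC(=O)c1ccc2OC(C)(C)CCc2c1O | intermediate
5 | 1-(5-methoxy-2,2-dimethylchroman-6-yl)ethan-1-one | CC(=O)c1ccc2OC(C)(C)CCc2c1OC | intermediate
6 | methyl 2-(5-methoxy-2,2-dimethylchroman-6-yl)acetate | COC(=O)Cc1ccc2OC(C)(C)CCc2c1OC | intermediate
7 | dimethyl 2-(5-methoxy-2,2-dimethylchroman-6-yl)malonate | COC(=O)C(C(=O)OC)c1ccc2OC(C)(C)CCc2c1OC | intermediate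
8 | 2-(5-methoxy-2,2-dimethylchroman-6-yl)propane-1,3-diol | OCC(CO)c1ccc2OC(C)(C)CCc2c1OC | intermediate
9 | racemic 3-hydroxy-2-(5-methoxy-2,2-dimethylchroman-6-yl)propyl 4-methylbenzenesulfonate (present as its lithium alkoxide) | Cc1ccc(cc1)S(=O)(=O)OCC(CO)c1ccc2OC(C)(C)CCc2c1OC | intermediate (not isolated)
10 | 5-methoxy-2,2-dimethyl-6-(oxetan-3-yl)chroman | C1OCC1c1ccc2OC(C)(C)CCc2c1OC | intermediate
11 | 2-chloro-1,1-dimethoxyethane | COC(CCl)OC | starting material
12 | lithium methoxyacetylide | [Li]C#COC | intermediate (not isolated)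
13 | racemic 5-methoxy-2-(5-methoxy-2,2-dimethylchroman-6-yl)pent-4-yn-1-ol | COC#CCC(CO)c1ccc2OC(C)(C)CCc2c1OC | intermediate
14 | racemic tert-butyl{[5-methoxy-2-(5-methoxy-2,2-dimethylchroman-6-yl)pent-4-yn-1-yl]oxy}dimethylsilane | COC#CCC(CO[Si](C)(C)C(C)(C)C)c1ccc2OC(C)(C)CCc2c1OC | intermediate
15 | 3-ethoxycyclobut-2-en-1-one | CCOC1=CC(=O)C1 | starting material
16 | 3-(benzyloxy)cyclobut-2-en-1-one | O=C1C=C(OCc2ccccc2)C1 | intermediate
17 | 3-(benzyloxy)buta-1,3-dien-1-one | O=C=CC(=C)OCc1ccccc1 | intermediate (not isolated)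
18 | 4-[1-(benzyloxy)ethenyl]-2-[3-(tert-butyldimethylsilyloxy)-2-(5-methoxy-2,2-dimethylchroman-6-yl)propyl]-3-methoxycyclobut-2-en-1-one (racemic, mixture of diastereomers) | O=C1C(CC(CO[Si](C)(C)C(C)(C)C)c2ccc3OC(C)(C)CCc3c2OC)=C(OC)C1C(=C)OCc1ccccc1 | intermediate (not isolated)
19 | racemic (3E)-5-(benzyloxy)-2-[3-(tert-butyldimethylsilyloxy)-2-(5-methoxy-2,2-dimethylchroman-6-yl)propyl]-3-methoxyhexa-1,3,5-trien-1-one (ketene carbon and vinyl group cis) | O=C=C(CC(CO[Si](C)(C)C(C)(C)C)c1ccc2OC(C)(C)CCc2c1OC)/C(OC)=C\C(=C)OCc1ccccc1 | intermediate (not isolated)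
20 | racemic 5-(benzyloxy)-2-[3-(tert-butyldimethylsilyloxy)-2-(5-methoxy-2,2-dimethylchroman-6-yl)propyl]-3-methoxycyclohexa-2,4-dien-1-one | O=C1CC(OCc2ccccc2)=CC(OC)=C1CC(CO[Si](C)(C)C(C)(C)C)c1ccc2OC(C)(C)CCc2c1OC | intermediate (not isolated)
21 | racemic 5-(benzyloxy)-2-[3-(tert-butyldimethylsilyloxy)-2-(5-methoxy-2,2-dimethylchroman-6-yl)propyl]-3-methoxyphenol | COc1cc(OCc2ccccc2)cc(O)c1CC(CO[Si](C)(C)C(C)(C)C)c1ccc2OC(C)(C)CCc2c1OC | intermediate
22 | racemic 5-(benzyloxy)-2-[3-hydroxy-2-(5-methoxy-2,2-dimethylchroman-6-yl)propyl]-3-methoxyphenol | COc1cc(OCc2ccccc2)cc(O)c1CC(CO)c1ccc2OC(C)(C)CCc2c1OC | intermediate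
23 | racemic 3-[4-(benzyloxy)-2-hydroxy-6-methoxyphenyl]-2-(5-methoxy-2,2-dimethylchroman-6-yl)propanal | COc1cc(OCc2ccccc2)cc(O)c1CC(C=O)c1ccc2OC(C)(C)CCc2c1OC | intermediate (not isolated)
24 | 7-(benzyloxy)-5-methoxy-3-(5-methoxy-2,2-dimethylchroman-6-yl)chroman-2-ol (racemic, mixture of diastereomers) | COc1cc(OCc2ccccc2)cc2OC(O)C(Cc12)c1ccc2OC(C)(C)CCc2c1OC | intermediate (not isolated)
25 | racemic 7-(benzyloxy)-5-methoxy-3-(5-methoxy-2,2-dimethylchroman-6-yl)chroman-2-one | COc1cc(OCc2ccccc2)cc2OC(=O)C(Cc12)c1ccc2OC(C)(C)CCc2c1OC | intermediate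
26 | racemic 7-(benzyloxy)-5-methoxy-3-(5-methoxy-2,2-dimethylchroman-6-yl)-3-(phenylselanyl)chroman-2-one | COc1cc(OCc2ccccc2)cc2OC(=O)C(Cc12)([Se]c1ccccc1)c1ccc2OC(C)(C)CCc2c1OC | intermediate (not isolated)
27 | 7-(benzyloxy)-5-methoxy-3-(5-methoxy-2,2-dimethylchroman-6-yl)-3-(phenylseleninyl)chroman-2-one (racemic, mixture of diastereomers) | COc1cc(OCc2ccccc2)cc2OC(=O)C(Cc12)([Se](=O)c1ccccc1)c1ccc2OC(C)(C)CCc2c1OC | intermediate (not isolated)
28 | 7-(benzyloxy)-5-methoxy-3-(5-methoxy-2,2-dimethylchroman-6-yl)-2H-chromen-2-one | COc1cc(OCc2ccccc2)cc2oc(=O)c(cc12)-c1ccc2OC(C)(C)CCc2c1OC | intermediate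
29 | 7-hydroxy-5-methoxy-3-(5-methoxy-2,2-dimethylchroman-6-yl)-2H-chromen-2-one | COc1c(-c2cc3c(OC)cc(O)cc3oc2=O)ccc2c1CCC(C)(C)O2 | target

Total step count: 15. Longest linear sequence: 14 steps (steps 1–9 and 11–15, from 2,4-dihydroxyacetophenone); step 10 is a one-step side branch.

Steps most likely to fail

Step 11. Vinylketene 17 may dimerize, or acylate the product phenol, faster than the hindered internal ynol ether captures it. The second ring opening and the 6π closure may also need temperatures at which the electron-rich partners decompose. The fallback buys the phloroglucinol ring instead of building it; it sets out from 6 and comes back at 28. Ester 6 is saponified (LiOH, THF–H2O) to 2-(5-methoxy-2,2-dimethylchroman-6-yl)acetic acid F1. Purchased 2,4,6-trihydroxybenzaldehyde is benzylated at its non-chelated 4-OH (BnBr, NaHCO3, DMF) to 4-(benzyloxy)-2,6-dihydroxybenzaldehyde F2. One of the two chelated hydroxyls is then methylated (MeI, 1 equiv, K2CO3, acetone) to 4-(benzyloxy)-2-hydroxy-6-methoxybenzaldehyde F3. Perkin–Oglialoro condensation of F1 with F3 (Ac2O, Et3N, 120 °C) gives coumarin 28 directly, and step 15 follows.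

Step 8. The diethylamine and lithium methoxide that accompany acetylide 12 may tie up BF3·OEt2 or quench the acetylide. The Lewis acid may ionize the electron-rich 3-aryloxetane. The hydroxy ynol ether may hydrate on work-up. The fallback avoids the Lewis acid; it sets out from 8 and comes back at 14. Diol 8 is monosilylated (NaH, 1 equiv, TBSCl, THF) to racemic 3-(tert-butyldimethylsilyloxy)-2-(5-methoxy-2,2-dimethylchroman-6-yl)propan-1-ol F4. This is converted (I2, PPh3, imidazole, CH2Cl2) into racemic tert-butyl[3-iodo-2-(5-methoxy-2,2-dimethylchroman-6-yl)propoxy]dimethylsilane F5. Alkylation of lithium methoxyacetylide 12 (from 11 and LiNEt2) with F5 in THF–DMPU at −78 → 0 °C gives 14 without passing through 10 and 13.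

Step 13. The oxidant may attack the very electron-rich free phenol ring before the aldehyde has tied the phenol up as the lactol. The fallback masks the phenol and oxidizes the chain to the acid; it sets out from 21 and comes back at 25. Phenol 21 is acetylated (Ac2O, pyridine) to racemic 5-(benzyloxy)-2-[3-(tert-butyldimethylsilyloxy)-2-(5-methoxy-2,2-dimethylchroman-6-yl)propyl]-3-methoxyphenyl acetate F6. Desilylation with HF·pyridine in THF gives racemic 5-(benzyloxy)-2-[3-hydroxy-2-(5-methoxy-2,2-dimethylchroman-6-yl)propyl]-3-methoxyphenyl acetate F7. Oxidation with catalytic TEMPO and PhI(OAc)2 in MeCN–H2O gives racemic 3-[2-acetoxy-4-(benzyloxy)-6-methoxyphenyl]-2-(5-methoxy-2,2-dimethylchroman-6-yl)propanoic acid F8. Methanolysis of the aryl acetate (K2CO3, MeOH) gives racemic 3-[4-(benzyloxy)-2-hydroxy-6-methoxyphenyl]-2-(5-methoxy-2,2-dimethylchroman-6-yl)propanoic acid F9. On acidification and warming with catalytic TsOH in toluene, F9 lactonizes to 25.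

Further compounds
F1 | step 11 | 2-(5-methoxy-2,2-dimethylchroman-6-yl)acetic acid | OC(=O)Cc1ccc2OC(C)(C)CCc2c1OC
F2 | step 11 | 4-(benzyloxy)-2,6-dihydroxybenzaldehyde | O=Cc1c(O)cc(OCc2ccccc2)cc1O
F3 | step 11 | 4-(benzyloxy)-2-hydroxy-6-methoxybenzaldehyde | COc1cc(OCc2ccccc2)cc(O)c1C=O
F4 | step 8 | racemic 3-(tert-butyldimethylsilyloxy)-2-(5-methoxy-2,2-dimethylchroman-6-yl)propan-1-ol | OCC(CO[Si](C)(C)C(C)(C)C)c1ccc2OC(C)(C)CCc2c1OC
F5 | step 8 | racemic tert-butyl[3-iodo-2-(5-methoxy-2,2-dimethylchroman-6-yl)propoxy]dimethylsilane | ICC(CO[Si](C)(C)C(C)(C)C)c1ccc2OC(C)(C)CCc2c1OC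
F6 | step 13 | racemic 5-(benzyloxy)-2-[3-(tert-butyldimethylsilyloxy)-2-(5-methoxy-2,2-dimethylchroman-6-yl)propyl]-3-methoxyphenyl acetate | COc1cc(OCc2ccccc2)cc(OC(C)=O)c1CC(CO[Si](C)(C)C(C)(C)C)c1ccc2OC(C)(C)CCc2c1OC
F7 | step 13 | racemic 5-(benzyloxy)-2-[3-hydroxy-2-(5-methoxy-2,2-dimethylchroman-6-yl)propyl]-3-methoxyphenyl acetate | COc1cc(OCc2ccccc2)cc(OC(C)=O)c1CC(CO)c1ccc2OC(C)(C)CCc2c1OC
F8 | step 13 | racemic 3-[2-acetoxy-4-(benzyloxy)-6-methoxyphenyl]-2-(5-methoxy-2,2-dimethylchroman-6-yl)propanoic acid | COc1cc(OCc2ccccc2)cc(OC(C)=O)c1CC(C(O)=O)c1ccc2OC(C)(C)CCc2c1OC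
F9 | step 13 | racemic 3-[4-(benzyloxy)-2-hydroxy-6-methoxyphenyl]-2-(5-methoxy-2,2-dimethylchroman-6-yl)propanoic acid | COc1cc(OCc2ccccc2)cc(O)c1CC(C(O)=O)c1ccc2OC(C)(C)CCc2c1OC
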